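## The problem

Target **19** is the 4-methoxybenzoate of a 1,4-epoxyeudesman-6-ol; eudesmane numbering is used throughout. Ring A (C5–C10) is a cyclohexane carrying the C10 methyl group, the C7 isopropyl group and the C6 ester. Ring B (C1–C5 with C10) is bridged by oxygen between C1 and C4, which makes it a 7-oxanorbornane, and the two rings are trans-fused across C5–C10, with C5–H and C10–CH3 on opposite faces. Six stereocentres must be set (C1, C4, C5, C6, C7, C10), two of them fully substituted (C4, C10). The trans fusion onto a norbornane frame is strained, and the isopropyl group stands cis to C5–H and to the C6 oxygen, an arrangement that equilibration cannot be relied on to deliver. A chain of control is available: C7 can be bought and can direct C10 across a cyclohexenone; C10 shields one face of C5; the C5 enolate fixes C4 through the aldol topology; a C4 hydroxyl can deliver hydride to C6; and C4 with C10 governs C1. The aryl ester will not survive saponification, strong hydride donors or a hot basic deoxygenation, the strained oxygen bridge is at risk with strong acids, and C5 and C7 can epimerise whenever C6 is a ketone. The enabling feature is the oxolane O–C1–C10–C5–C4 hidden in ring B: C4 is an ether carbon whose last bond, to C3, completes ring B, and in the oxolane without that bond C4–H is tertiary, oxygen-activated and five atoms from C3 when C1 carries a two-carbon acyl group on the same face.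

## Retrosynthesis

**19 ⇒ 17.** The C2 methylene is traced back to a ketone. No ring bond is cut, but a carbonyl at C2 is exactly what an acyl carbenoid leaves behind. Its removal through tosylhydrazone **18** needs only conditions that the ester tolerates.

**17 ⇒ 16 (key cut, C3–C4).** Ring B is opened at C3–C4, giving oxolane diazo ketone **16**. The neighbouring cuts are weaker: breaking C4–O or C1–O asks for a cation at C4 or a displacement across a cyclohexane, and breaking C1–C2 or C2–C3 asks for bond formation at a carbon next to a quaternary centre with no activating group. The C3–C4 cut removes one ring and all of the norbornane strain and leaves C4 as an ordinary secondary ether stereocentre. The forward reaction must insert into C4–H with retention, which requires the diazoacetyl group and C4–H to be cis on the oxolane.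

**16 ⇒ 14 ⇒ 13.** C2–C3 is cut to acid **14** (through chloride **15**) and a diazomethane equivalent, and **14** is traced to primary alcohol **13**. The precursor is simpler by the diazo group and by one carbon.

**13 ⇒ 12 (O–C1).** The oxolane is opened at O–C1 to the γ,δ-unsaturated alcohol **12**, in which C10 carries a vinyl group (C1=C2) and C5 a 1-hydroxyethyl group (C4). Cutting C4–O instead would need C1 as a free-standing carbinol stereocentre and an inversion at C4. The forward oxidative cyclisation must give the 2,5-trans oxolane with the new CH2OH cis to the C10 methyl group.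

**12 ⇒ 11 ⇒ 9 ⇒ 8 (ester C–O, with 10).** The anisoate is installed before the cyclisation. A free C6 hydroxyl, cis to the vinyl group, would itself add to the alkene and give a bridged ether, so the ester of the target also serves as the protecting group. Because the side-chain hydroxyl of diol **8** is the more accessible one, it is masked first (**9**), the ring hydroxyl is acylated with **10** (**11**), and the silyl group is removed (**12**).

**8 ⇒ 7 (C6–H).** The C6 carbinol is traced to β-hydroxy ketone **7**. The C4 hydroxyl sits on the face from which hydride must arrive, so an internally delivered reduction sets C6 as the 1,3-anti diol.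

**7 ⇒ 3 + 4 (C4–C5).** An aldol cut gives acetaldehyde **4** and the regiodefined enolate held as silyl enol ether **3** (reacting through **5** and **6**). The forward reaction must place the side chain trans to the vinyl group and must be syn-selective, since the syn aldol is the one that places C4–H cis to the later diazoacetyl group.

**3 ⇒ 1 + 2 (C1–C10).** Conjugate addition of vinylmagnesium bromide **2** to (S)-piperitone **1** makes the quaternary C10 and supplies C7 from the chiral pool. The vinyl group must enter cis to the isopropyl group.

## Roads not taken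

**Alternative 1:** The cut is C5–C10, taken back through a 1,2-shift to a C6–C10 bond and, behind that, to an oxygen-bridged seven-membered ring from a [4+3] cycloaddition of an oxyallyl cation with 2-methylfuran **A2**. In the forward key step KOt-Bu deprotonates a tertiary C6 alcohol, the C6–C10 bond migrates to C5 as an equatorial sulfonate leaves, and the trans-fused enone 1,4-epoxyeudesm-7(11)-en-6-one **A1** results.
- Merits: the bridge and the C4 ether carbon are secured at the outset by a cycloaddition, the shift is stereospecific, and no diazo compound is handled.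
- Weak points: an unsymmetrical cation and an unsymmetrical furan raise regiochemical and endo/exo questions, and there is no chiral-pool handle, so the absolute configuration needs a separate solution. After **A1** both C7 and C6 must be set on the finished tricycle: C7 by hydrogenating a tetrasubstituted enone double bond to the epimer that is likely the less stable one next to a ketone, and C6 by a reduction with no directing group.
- Comparison: it reaches the strained core earlier than the chosen plan and is probably no longer. The chosen plan buys C7 and sets C6 by internal hydride delivery before the rings are closed, at the price of more functional-group steps.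

**Alternative 2:** Two bonds are cut together, C5–C6 and C4–O. In the forward key step Me2AlCl activates a C6 aldehyde tethered to C10 of a cyclohexenol, C5 of the C4=C5 double bond attacks it to close ring A, and the C1 hydroxyl captures the C4 cation to close the bridge, giving 1,4-epoxyeudesman-6-ol **A3**.
- Merits: two rings and three stereocentres (C4, C5, C6) form in one operation, and **A3** is a single acylation with **10** away from **19**. This endgame is better than the one chosen here.
- Weak points: the aldehyde has an epimerisable C7 beside it under Lewis acid. The closure must be trans across C5–C10 while ring B becomes a boat, and a cis closure cannot be trapped by the hydroxyl. An ene pathway that simply loses a proton competes with cation capture. The precursor needs C1, C7 and C10 set independently, two of them remote from each other.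
- Comparison: the chosen plan is longer after its key step but relays stereochemistry centre to centre from C7 and never depends on the fate of a free carbocation.

**Alternative 3:** The cuts are C1–C10 and C4–C5, with ring B and the bridge coming from **A2** as the diene and ring A from **1**. In the forward key step irradiation of **1** in excess **A2** adds the furan α-carbons across the enone double bond and gives the trans-fused 1,4-epoxyeudesm-2-en-6-one **A4**.
- Merits: this is by far the shortest road. The whole skeleton, trans fusion and bridge included, comes from two purchasable compounds in one step, and hydrogenation, C6 reduction and acylation would finish the synthesis in about four steps against twelve here.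
- Weak points: photoadditions of this kind typically give [2+2] and cis-fused products alongside, and a β,β-disubstituted enone makes the quaternary C10 harder to form. The methyl group of **A2** must end at C4 and not at C1. The remote C7 centre must choose the enone face. **A4** has C5–H next to a ketone on a strained trans fusion and should epimerise easily. The later C6 reduction has no directing group, and hydride would have to arrive from the face of the C10 methyl group.
- Comparison: if those selectivities held, this road would be clearly superior in step economy. The chosen plan gives up brevity for one controlled event per stereocentre and closes the strained ring when no enolisable centre flanks the ring fusion.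

Key step: step 10

Assumption: (S)-piperitone **1** is taken as purchasable in high enantiomeric purity, and C5 and C7 are assumed to hold their configuration under the non-basic conditions used while C6 is a ketone.

## Route

Step 1
Reactants: 1 (6S)-3-methyl-6-(propan-2-yl)cyclohex-2-en-1-one [(S)-piperitone]; 2 vinylmagnesium bromide
Product: 3 trimethyl{[(3R,6S)-3-ethenyl-3-methyl-6-(propan-2-yl)cyclohex-1-en-1-yl]oxy}silane
Conditions: 2 (1.5 equiv), CuBr·SMe2 (10 mol %), TMSCl, HMPA, THF, −78 °C; Et3N
Reagents that add atoms: chlorotrimethylsilane, C[Si](C)(C)Cl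
Why: Copper-catalysed conjugate addition of a Grignard reagent accelerated by chlorotrimethylsilane is established for β,β-disubstituted cyclohexenones and traps the enolate regiospecifically as the silyl enol ether. The vinyl group should enter C10 axially on the half-chair that keeps the C7 isopropyl group equatorial, that is cis to isopropyl, which sets C10.

Step 2
Reactants: 3 silyl enol ether; 4 acetaldehyde
Product: 7 (2S,3R,6S)-3-ethenyl-2-[(1R)-1-hydroxyethyl]-3-methyl-6-(propan-2-yl)cyclohexan-1-one, via lithium enolate 5 (not isolated), via titanium triisopropoxide enolate 6 (not isolated)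
Conditions: MeLi, THF, 0 °C; ClTi(OiPr)3, −78 °C; 4, −78 °C; aq NH4F
Reagents that add atoms: methyllithium, [Li]C (lithium of 5); chlorotitanium triisopropoxide, CC(C)O[Ti](Cl)(OC(C)C)OC(C)C (titanium triisopropoxide of 6)
Why: Methyllithium cleaves the silyl enol ether to the regiodefined enolate, and titanium triisopropoxide enolates of cyclic ketones are known to favour the syn aldol, unlike lithium, magnesium or boron enolates. The aldehyde should attack C5 axially on the face away from the pseudoaxial C10 vinyl group and the C7 isopropyl group, placing the side chain trans to vinyl (C5), and the syn topology then sets C4. Both metals are removed in the aqueous work-up, so neither remains in 7.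

Step 3
Reactants: 7 β-hydroxy ketone
Product: 8 (1R,2S,3R,6S)-3-ethenyl-2-[(1R)-1-hydroxyethyl]-3-methyl-6-(propan-2-yl)cyclohexan-1-ol
Conditions: Me4NBH(OAc)3, MeCN–AcOH, −30 °C
Reagents that add atoms: none
Why: Evans–Saksena reduction: the C4 hydroxyl exchanges onto boron and delivers hydride to C6 through a chair transition state, giving the 1,3-anti diol. The side chain lies on the ring face of the C10 methyl group, so hydride arrives from that face and the new C6 hydroxyl is cis to vinyl and isopropyl, as the target requires.

Step 4
Reactants: 8 diol
Product: 9 (1R,2R,3R,6S)-2-[(1R)-1-{[tert-butyl(dimethyl)silyl]oxy}ethyl]-3-ethenyl-3-methyl-6-(propan-2-yl)cyclohexan-1-ol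
Conditions: TBSOTf (1.05 equiv), 2,6-lutidine, CH2Cl2, −78 °C
Reagents that add atoms: tert-butyldimethylsilyl trifluoromethanesulfonate, CC(C)(C)[Si](C)(C)OS(=O)(=O)C(F)(F)F
Why: Sterically discriminating silylation: the side-chain carbinol carries a methyl group and one branched carbon, whereas the ring carbinol is flanked by two branched carbons, so the silyl group should go to the C4 oxygen.

Step 5
Reactants: 9 mono-silyl ether; 10 4-methoxybenzoyl chloride
Product: 11 (1R,2R,3R,6S)-2-[(1R)-1-{[tert-butyl(dimethyl)silyl]oxy}ethyl]-3-ethenyl-3-methyl-6-(propan-2-yl)cyclohexyl 4-methoxybenzoate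
Conditions: 10, DMAP, Et3N, CH2Cl2, 40 °C
Reagents that add atoms: none
Why: DMAP-catalysed acyl transfer esterifies hindered secondary alcohols without forming an alkoxide, which avoids silyl migration between the two oxygens. The ester now also blocks the C6 oxygen from adding to the vinyl group.

Step 6
Reactants: 11 silyl ether ester
Product: 12 (1R,2S,3R,6S)-3-ethenyl-2-[(1R)-1-hydroxyethyl]-3-methyl-6-(propan-2-yl)cyclohexyl 4-methoxybenzoate
Conditions: HF·pyridine, THF, 0 °C to rt
Reagents that add atoms: none
Why: Fluoride-mediated desilylation under buffered, non-basic conditions leaves the aryl ester in place and gives no alkoxide that could trigger acyl migration.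

Step 7
Reactants: 12 hydroxy alkene
Product: 13 (1S,3R,3aS,4R,5S,7aS)-1-(hydroxymethyl)-3,7a-dimethyl-5-(propan-2-yl)octahydro-2-benzofuran-4-yl 4-methoxybenzoate
Conditions: Co(modp)2 [bis(1-morpholinocarbamoyl-4,4-dimethylpentane-1,3-dionato)cobalt] (20 mol %), O2 (1 atm), t-BuOOH (cat.), i-PrOH, 55 °C
Reagents that add atoms: dioxygen, O=O
Why: Mukaiyama aerobic oxidative cyclisation of pent-4-en-1-ol-type secondary alcohols gives 2,5-trans 2-(hydroxymethyl)oxolanes. Here the trans isomer is also the one with CH2OH cis to the angular C10 methyl group, so the intrinsic trans preference of the method should set C1 as required.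

Step 8
Reactants: 13 primary alcohol
Product: 14 (1S,3R,3aS,4R,5S,7aS)-4-[(4-methoxybenzoyl)oxy]-3,7a-dimethyl-5-(propan-2-yl)octahydro-2-benzofuran-1-carboxylic acid
Conditions: TEMPO (cat.), PhI(OAc)2, MeCN–H2O, rt
Reagents that add atoms: water, O
Why: Nitroxyl-catalysed oxidation with PhI(OAc)2 in aqueous acetonitrile takes primary alcohols to acids through the aldehyde hydrate without base, so the C1 centre next to the new carbonyl and the ester are not endangered.

Step 9
Reactants: 14 carboxylic acid
Product: 16 (1S,3R,3aS,4R,5S,7aS)-1-(2-diazoacetyl)-3,7a-dimethyl-5-(propan-2-yl)octahydro-2-benzofuran-4-yl 4-methoxybenzoate, via acid chloride 15 (not isolated)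
Conditions: (COCl)2, DMF (cat.), CH2Cl2, 0 °C to rt; then TMSCHN2, MeCN–THF, 0 °C
Reagents that add atoms: oxalyl chloride, O=C(Cl)C(Cl)=O (chlorine of 15); trimethylsilyldiazomethane, C[Si](C)(C)C=[N+]=[N-] (CHN2 of 16)
Why: Acylation of a diazoalkane by an acid chloride is the first stage of the Arndt–Eistert sequence; with the silyl reagent, chloride removes the silyl group and no amine base is needed. Working base-free avoids ketene formation from the α-alkoxy acid chloride and so protects C1.

Step 10
Reactants: 16 oxolane diazo ketone
Product: 17 (1S,4S,4aR,5R,6S,8aS)-4,8a-dimethyl-2-oxo-6-(propan-2-yl)decahydro-1,4-epoxynaphthalen-5-yl 4-methoxybenzoate [2-oxo-1,4-epoxyeudesman-6-yl 4-methoxybenzoate]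
Conditions: Rh2(OAc)4 (2 mol %), CH2Cl2, rt, slow addition of 16
Reagents that add atoms: none
Why: Rh2(OAc)4 decomposes the diazo ketone with loss of N2 to an electrophilic rhodium carbenoid at C3, which inserts into the C4–H bond through a three-centre transition state stabilised by the adjacent oxygen lone pair, forming C3–C4. The closest known reaction type is the Rh2(OAc)4-catalysed intramolecular 1,5 C–H insertion of α-diazo ketones next to an ether oxygen, which gives oxolan-3-ones. Counted through oxygen, the closure is that 1,5 insertion and makes the five-membered ring C3–C2–C1–O–C4; counted through C10 and C5, the same bond closes six-membered ring B across the oxolane, and together they form the 7-oxanorbornan-2-one. C4 is the only new stereocentre and is fixed by retention, so it is controlled by the C4 configuration from the aldol of step 2. The insertion is geometrically possible only because the diazoacetyl group and C4–H are cis on the oxolane, which steps 2 and 7 secure. The selectivity needed is for the tertiary, oxygen-activated C4–H over the C–H bonds of the cis C10 methyl group, which are equally distant but primary and unactivated, and over the C5 and C9 hydrogens, which lie on the far face. The carbenoid carbon has only the carbonyl carbon as a neighbour, so no 1,2-hydride shift can compete, and slow addition keeps carbene dimerisation down.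

Step 11
Reactants: 17 tricyclic ketone
Product: 18 (1S,4S,4aR,5R,6S,8aS)-4,8a-dimethyl-2-[2-(4-methylbenzenesulfonyl)hydrazinylidene]-6-(propan-2-yl)decahydro-1,4-epoxynaphthalen-5-yl 4-methoxybenzoate (C=N geometry not defined)
Conditions: TsNHNH2, EtOH, 60 °C
Reagents that add atoms: 4-methylbenzenesulfonohydrazide, Cc1ccc(cc1)S(=O)(=O)NN
Why: Condensation of a ketone with tosylhydrazide. The only α-stereocentre is the C1 bridgehead, which cannot enolise, and the ester is inert to these conditions.

Step 12
Reactants: 18 tosylhydrazone
Product: 19 (1R,4S,4aR,5R,6S,8aS)-4,8a-dimethyl-6-(propan-2-yl)decahydro-1,4-epoxynaphthalen-5-yl 4-methoxybenzoate [(1R,4S,5R,6R,7S,10S)-1,4-epoxyeudesman-6-yl 4-methoxybenzoate]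
Conditions: catecholborane, CHCl3, 0 °C; then NaOAc·3H2O, 60 °C
Reagents that add atoms: none
Why: Mild tosylhydrazone deoxygenation, the catecholborane variant of the Wolff–Kishner reduction: catecholborane reduces the C=N bond, and acetate then induces loss of sulfinate and N2 to leave the methylene, under conditions that esters survive. Opening of the bridge by β-elimination from C2 is excluded because it would place a double bond at the C1 bridgehead.

## Compound list

1 | (6S)-3-methyl-6-(propan-2-yl)cyclohex-2-en-1-one, (S)-piperitone | CC1=CC(=O)[C@H](C(C)C)CC1 | starting material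
2 | vinylmagnesium bromide | C=C[Mg]Br | starting material
3 | trimethyl{[(3R,6S)-3-ethenyl-3-methyl-6-(propan-2-yl)cyclohex-1-en-1-yl]oxy}silane | C[Si](C)(C)OC1=C[C@@](C)(C=C)CC[C@H]1C(C)C | intermediate
4 | acetaldehyde | CC=O | starting material
5 | lithium (3R,6S)-3-ethenyl-3-methyl-6-(propan-2-yl)cyclohex-1-en-1-olate | [Li]OC1=C[C@@](C)(C=C)CC[C@H]1C(C)C | intermediate (not isolated)
6 | tri(propan-2-yloxy)titanium (3R,6S)-3-ethenyl-3-methyl-6-(propan-2-yl)cyclohex-1-en-1-olate | CC(C)O[Ti](OC(C)C)(OC(C)C)OC1=C[C@@](C)(C=C)CC[C@H]1C(C)C | intermediate (not isolated)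
7 | (2S,3R,6S)-3-ethenyl-2-[(1R)-1-hydroxyethyl]-3-methyl-6-(propan-2-yl)cyclohexan-1-one | O=C1[C@H](C(C)C)CC[C@](C)(C=C)[C@H]1[C@@H](C)O | intermediate
8 | (1R,2S,3R,6S)-3-ethenyl-2-[(1R)-1-hydroxyethyl]-3-methyl-6-(propan-2-yl)cyclohexan-1-ol | O[C@@H]1[C@H](C(C)C)CC[C@](C)(C=C)[C@H]1[C@@H](C)O | intermediate
9 | (1R,2R,3R,6S)-2-[(1R)-1-{[tert-butyl(dimethyl)silyl]oxy}ethyl]-3-ethenyl-3-methyl-6-(propan-2-yl)cyclohexan-1-ol | O[C@@H]1[C@H](C(C)C)CC[C@](C)(C=C)[C@H]1[C@@H](C)O[Si](C)(C)C(C)(C)C | intermediate
10 | 4-methoxybenzoyl chloride | COc1ccc(cc1)C(Cl)=O | starting material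
11 | (1R,2R,3R,6S)-2-[(1R)-1-{[tert-butyl(dimethyl)silyl]oxy}ethyl]-3-ethenyl-3-methyl-6-(propan-2-yl)cyclohexyl 4-methoxybenzoate | COc1ccc(cc1)C(=O)O[C@@H]1[C@H](C(C)C)CC[C@](C)(C=C)[C@H]1[C@@H](C)O[Si](C)(C)C(C)(C)C | intermediate
12 | (1R,2S,3R,6S)-3-ethenyl-2-[(1R)-1-hydroxyethyl]-3-methyl-6-(propan-2-yl)cyclohexyl 4-methoxybenzoate | COc1ccc(cc1)C(=O)O[C@@H]1[C@H](C(C)C)CC[C@](C)(C=C)[C@H]1[C@@H](C)O | intermediate
13 | (1S,3R,3aS,4R,5S,7aS)-1-(hydroxymethyl)-3,7a-dimethyl-5-(propan-2-yl)octahydro-2-benzofuran-4-yl 4-methoxybenzoate | COc1ccc(cc1)C(=O)O[C@@H]1[C@H](C(C)C)CC[C@]2(C)[C@@H](CO)O[C@H](C)[C@@H]12 | intermediate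
14 | (1S,3R,3aS,4R,5S,7aS)-4-[(4-methoxybenzoyl)oxy]-3,7a-dimethyl-5-(propan-2-yl)octahydro-2-benzofuran-1-carboxylic acid | COc1ccc(cc1)C(=O)O[C@@H]1[C@H](C(C)C)CC[C@]2(C)[C@@H](C(=O)O)O[C@H](C)[C@@H]12 | intermediate
15 | (1S,3R,3aS,4R,5S,7aS)-1-(chlorocarbonyl)-3,7a-dimethyl-5-(propan-2-yl)octahydro-2-benzofuran-4-yl 4-methoxybenzoate | COc1ccc(cc1)C(=O)O[C@@H]1[C@H](C(C)C)CC[C@]2(C)[C@@H](C(Cl)=O)O[C@H](C)[C@@H]12 | intermediate (not isolated)
16 | (1S,3R,3aS,4R,5S,7aS)-1-(2-diazoacetyl)-3,7a-dimethyl-5-(propan-2-yl)octahydro-2-benzofuran-4-yl 4-methoxybenzoate | COc1ccc(cc1)C(=O)O[C@@H]1[C@H](C(C)C)CC[C@]2(C)[C@@H](C(=O)C=[N+]=[N-])O[C@H](C)[C@@H]12 | intermediate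
17 | (1S,4S,4aR,5R,6S,8aS)-4,8a-dimethyl-2-oxo-6-(propan-2-yl)decahydro-1,4-epoxynaphthalen-5-yl 4-methoxybenzoate | COc1ccc(cc1)C(=O)O[C@@H]1[C@H](C(C)C)CC[C@]2(C)[C@H]3C(=O)C[C@](C)(O3)[C@@H]12 | intermediate
18 | (1S,4S,4aR,5R,6S,8aS)-4,8a-dimethyl-2-[2-(4-methylbenzenesulfonyl)hydrazinylidene]-6-(propan-2-yl)decahydro-1,4-epoxynaphthalen-5-yl 4-methoxybenzoate | COc1ccc(cc1)C(=O)O[C@@H]1[C@H](C(C)C)CC[C@]2(C)[C@H]3C(=NNS(=O)(=O)c4ccc(C)cc4)C[C@](C)(O3)[C@@H]12 | intermediate
19 | (1R,4S,4aR,5R,6S,8aS)-4,8a-dimethyl-6-(propan-2-yl)decahydro-1,4-epoxynaphthalen-5-yl 4-methoxybenzoate | COc1ccc(C(=O)O[C@@H]2[C@H](C(C)C)CC[C@]3(C)[C@H]4CC[C@](C)(O4)[C@@H]23)cc1 | target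

## Step count and risks

Total step count: 12. Longest linear sequence: 12 steps, from **1** to **19**.

**Step 10 (key step).** The most likely failure is loss of site selectivity. Bridging the oxolane builds in the strain of a trans-fused 7-oxanorbornane, so the carbenoid may instead insert into a C–H bond of the cis C10 methyl group, which is equally distant and leads to a strain-free cyclopentanone, or it may be consumed by dimerisation. Fallback: use a longer-lived acceptor–acceptor carbenoid, which discriminates more strongly in favour of electron-rich tertiary C–H bonds. It sets out from acid **14**: activation with carbonyldiimidazole and reaction with Mg(O2CCH2CO2Et)2 gives the ethyl β-keto ester F1. Diazo transfer with 4-acetamidobenzenesulfonyl azide and Et3N gives the α-diazo β-keto ester F2. Rh2(OAc)4 then gives the tricyclic β-keto ester F3, and Krapcho dealkoxycarbonylation (LiCl, wet DMSO, 130 °C) returns to the route at **17**.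

**Step 1.** Facial selectivity at C10 may be poor, because methyl and vinyl are of similar size and the preference rests only on axial attack with an equatorial isopropyl group three carbons away. Fallback: replace substrate control by catalyst control. It sets out from **1**: copper-catalysed asymmetric conjugate addition of dimethyl(vinyl)aluminium with copper thiophene-2-carboxylate and a chiral phosphoramidite ligand, chosen in the sense that matches the substrate, gives (3S,6S)-3-ethenyl-3-methyl-6-(propan-2-yl)cyclohexan-1-one F4. Kinetic deprotonation at the methylene (LDA, −78 °C) and silylation with TMSCl return to the route at **3**.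

**Step 2.** The aldol may follow the closed transition state that cyclic enolates usually prefer and give mainly the anti adduct, or the hindered enolate may react slowly enough for retro-aldol and epimerisation at C5 to intervene. Fallback: accept the anti topology and correct C4 later by inversion. It sets out from **3**: the zinc enolate (MeLi, then ZnCl2) and **4** give the anti aldol F5. Narasaka–Prasad reduction (Et2BOMe, NaBH4) gives the syn diol F6, which has the correct C6 and the wrong C4. Mitsunobu reaction at the less hindered side-chain hydroxyl with 4-nitrobenzoic acid inverts C4 and gives the 4-nitrobenzoate F7. Acylation of the ring hydroxyl with **10** gives the diester F8, and selective methanolysis of the activated nitrobenzoate (NaN3, MeOH) returns to the route at **12**.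

**Step 4.** Silylation may not discriminate well enough between the two secondary hydroxyls, giving the regioisomer and the bis-silyl ether. Fallback: let the mechanism fix the site. It sets out from **7**: Evans–Tishchenko reduction with SmI2 (catalytic) and **4** reduces C6 in the same 1,3-anti sense and leaves the acyl group on the C4 oxygen, giving the hydroxy acetate F9. Acylation with **10** gives the acetate anisoate F10, and selective removal of the acetate (Mg(OMe)2, MeOH) returns to the route at **12**.

**Step 7.** Ring A must flip to place the isopropyl group axial before the trans-fused oxolane can close, so the cyclisation may be slow and end by reduction of the intermediate radical. The substrate may also override the usual trans preference and give the C1 epimer. Fallback: separate ring closure from the setting of C1. It sets out from **12**: iodoetherification (I2, NaHCO3, MeCN) gives the iodomethyl oxolane F11 as either C1 epimer. Elimination with DBU gives the exocyclic enol ether F12. Hydroboration with 9-borabicyclo[3.3.1]nonane from the face away from the C10 methyl group, followed by oxidation with NaBO3, returns to the route at **13**.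

## Further compounds

F1 | step 10 | ethyl 3-[(1S,3R,3aS,4R,5S,7aS)-4-(4-methoxybenzoyloxy)-3,7a-dimethyl-5-(propan-2-yl)octahydro-2-benzofuran-1-yl]-3-oxopropanoate | COc1ccc(cc1)C(=O)O[C@@H]1[C@H](C(C)C)CC[C@]2(C)[C@@H](C(=O)CC(=O)OCC)O[C@H](C)[C@@H]12
F2 | step 10 | ethyl 2-diazo-3-[(1S,3R,3aS,4R,5S,7aS)-4-(4-methoxybenzoyloxy)-3,7a-dimethyl-5-(propan-2-yl)octahydro-2-benzofuran-1-yl]-3-oxopropanoate | COc1ccc(cc1)C(=O)O[C@@H]1[C@H](C(C)C)CC[C@]2(C)[C@@H](C(=O)C(=[N+]=[N-])C(=O)OCC)O[C@H](C)[C@@H]12
F3 | step 10 | ethyl 6-(4-methoxybenzoyloxy)-2-oxo-1,4-epoxyeudesmane-3-carboxylate (C3 configuration open, other centres as in 17) | COc1ccc(cc1)C(=O)O[C@@H]1[C@H](C(C)C)CC[C@]2(C)[C@H]3C(=O)C(C(=O)OCC)[C@](C)(O3)[C@@H]12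
F4 | step 1 | (3S,6S)-3-ethenyl-3-methyl-6-(propan-2-yl)cyclohexan-1-one | O=C1C[C@@](C)(C=C)CC[C@H]1C(C)C
F5 | step 2 | (2S,3R,6S)-3-ethenyl-2-[(1S)-1-hydroxyethyl]-3-methyl-6-(propan-2-yl)cyclohexan-1-one | O=C1[C@H](C(C)C)CC[C@](C)(C=C)[C@H]1[C@H](C)O
F6 | step 2 | (1R,2S,3R,6S)-3-ethenyl-2-[(1S)-1-hydroxyethyl]-3-methyl-6-(propan-2-yl)cyclohexan-1-ol | O[C@@H]1[C@H](C(C)C)CC[C@](C)(C=C)[C@H]1[C@H](C)O
F7 | step 2 | side-chain (C4) 4-nitrobenzoate of diol 8, ring hydroxyl free | O[C@@H]1[C@H](C(C)C)CC[C@](C)(C=C)[C@H]1[C@@H](C)OC(=O)c1ccc(cc1)[N+](=O)[O-]
F8 | step 2 | ring (C6) 4-methoxybenzoate of F7 | COc1ccc(cc1)C(=O)O[C@@H]1[C@H](C(C)C)CC[C@](C)(C=C)[C@H]1[C@@H](C)OC(=O)c1ccc(cc1)[N+](=O)[O-]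
F9 | step 4 | side-chain (C4) acetate of diol 8, ring hydroxyl free | O[C@@H]1[C@H](C(C)C)CC[C@](C)(C=C)[C@H]1[C@@H](C)OC(C)=O
F10 | step 4 | ring (C6) 4-methoxybenzoate of F9 | COc1ccc(cc1)C(=O)O[C@@H]1[C@H](C(C)C)CC[C@](C)(C=C)[C@H]1[C@@H](C)OC(C)=O
F11 | step 7 | (3R,3aS,4R,5S,7aS)-1-(iodomethyl)-3,7a-dimethyl-5-(propan-2-yl)octahydro-2-benzofuran-4-yl 4-methoxybenzoate (C1 either configuration) | COc1ccc(cc1)C(=O)O[C@@H]1[C@H](C(C)C)CC[C@]2(C)C(CI)O[C@H](C)[C@@H]12
F12 | step 7 | (3R,3aS,4R,5S,7aS)-3,7a-dimethyl-1-methylidene-5-(propan-2-yl)octahydro-2-benzofuran-4-yl 4-methoxybenzoate | COc1ccc(cc1)C(=O)O[C@@H]1[C@H](C(C)C)CC[C@]2(C)C(=C)O[C@H](C)[C@@H]12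
A1 | alternative 1 | 1,4-epoxyeudesm-7(11)-en-6-one | O=C1C(=C(C)C)CC[C@]2(C)[C@H]3CC[C@](C)(O3)[C@@H]12
A2 | alternative 1 | 2-methylfuran | Cc1ccco1
A3 | alternative 2 | 1,4-epoxyeudesman-6-ol | O[C@@H]1[C@H](C(C)C)CC[C@]2(C)[C@H]3CC[C@](C)(O3)[C@@H]12
A4 | alternative 3 | trans-fused 1,4-epoxyeudesm-2-en-6-one | O=C1[C@H](C(C)C)CC[C@]2(C)[C@H]3C=C[C@](C)(O3)[C@@H]12
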